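Late cuts: N-CH3 goes back to N-CO2Me and the C8 phenol to its benzyl ether. Naphthalene ring C is then cut at C8'-C8a' and C5'-C4a'.
Enabling feature: ring C carries C5'-OMe and the C8' isoquinolinyl group para to each other, with C6'-H and C7'-H between them. C5', C6', C7', C8' are therefore C3, C4, C5, C6 of a 6-aryl-3-methoxy-2-pyrone. Ring D (C1'-C4', 2'-Me, 4'-OMe, C4a', C8a') is 3-methoxy-5-methylbenzyne, and only CO2 is lost.
The pyrone is cut at O1-C2 and C3-C4 to a C5 enaminone and methoxyketene. The enaminone comes from a C5 acetyl group, whose carbonyl also distinguishes O6 from O8 by chelation.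
Forward order of rings: benzene ring A is bought, hetero ring B closes by Bischler-Napieralski cyclisation, then the pyrone forms, then ring C closes onto the aryne that brings ring D.
Stereochemistry: C3 (R) is bought with the cyclic sulfamidate of N-Boc-D-alaninol. C1 (R, trans) comes from hydride reduction of the AlMe3-complexed imine. The biaryl axis is not controlled.

Key step: step 14

Remark: the SMILES string fixes C1 and C3 but not the sense of the C5-C8' axis, so the route aims at the (1R,3R) compound as drawn, and the two atropo-diastereomers expected from step 14 are separated by chromatography at 27 or at 29.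

Step 1
Reactants: 1 1,3-bis(benzyloxy)-5-bromobenzene; 2 tert-butyl (4R)-4-methyl-1,2,3-oxathiazolidine-3-carboxylate 2,2-dioxide
Product: 5 tert-butyl [(2R)-1-[3,5-bis(benzyloxy)phenyl]propan-2-yl]carbamate, via arylmagnesium bromide 3 (not isolated), via ring-opened N-sulfamate salt 4 (not isolated)
Conditions: 1, Mg, THF, 40 °C; then 2, CuBr·SMe2 (10 mol%), THF, -30 °C to rt; then 10% aq. citric acid, rt
Reagents that add atoms: none
Why: Copper-catalysed SN2 opening of a cyclic sulfamidate by an aryl Grignard reagent occurs at the primary carbon, so the later C3 stereocentre (R, from D-alaninol) is carried over untouched, and mild acid hydrolyses the N-sulfate while the Boc group stays.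

Step 2
Reactants: 5 tert-butyl [(2R)-1-[3,5-bis(benzyloxy)phenyl]propan-2-yl]carbamate
Product: 7 N-[(2R)-1-[3,5-bis(benzyloxy)phenyl]propan-2-yl]acetamide, via primary ammonium chloride 6 (not isolated)
Conditions: HCl (4 M in dioxane), CH2Cl2, rt; evaporate; Ac2O, Et3N, CH2Cl2, 0 °C to rt
Reagents that add atoms: acetic anhydride, CC(=O)OC(C)=O
Why: Acidolysis of the Boc group and N-acetylation are routine operations that touch neither the stereocentre nor the benzyl ethers and supply the amide whose acetyl carbons become C1 and its methyl group.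

Step 3
Reactants: 7 N-[(2R)-1-[3,5-bis(benzyloxy)phenyl]propan-2-yl]acetamide
Product: 8 (3R)-6,8-bis(benzyloxy)-1,3-dimethyl-3,4-dihydroisoquinoline
Conditions: POCl3, MeCN, reflux
Reagents that add atoms: none
Why: In this Bischler-Napieralski cyclodehydration the activated amide attacks a ring position that is ortho to one benzyloxy group and para to the other, and the symmetry of the arene allows only one regioisomer.

Step 4
Reactants: 8 (3R)-6,8-bis(benzyloxy)-1,3-dimethyl-3,4-dihydroisoquinoline
Product: 9 (1R,3R)-6,8-bis(benzyloxy)-1,3-dimethyl-1,2,3,4-tetrahydroisoquinoline (1,3-trans)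
Conditions: LiAlH4, AlMe3, THF, -78 °C to 0 °C
Reagents that add atoms: none
Why: In this hydride reduction of a Lewis acid-complexed cyclic imine, AlMe3 on nitrogen pushes the C3 methyl group into a pseudoaxial position and axial hydride delivery to C1 on that same face should set C1 as R, the 1,3-trans outcome established for this reagent pair on 1,3-dimethyl-3,4-dihydroisoquinolines.

Step 5
Reactants: 9 (1R,3R)-6,8-bis(benzyloxy)-1,3-dimethyl-1,2,3,4-tetrahydroisoquinoline
Product: 10 methyl (1R,3R)-6,8-bis(benzyloxy)-1,3-dimethyl-3,4-dihydroisoquinoline-2(1H)-carboxylate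
Conditions: ClCO2Me, Et3N, CH2Cl2, 0 °C to rt
Reagents that add atoms: methyl chloroformate, COC(=O)Cl
Why: N-acylation with a chloroformate removes the nucleophilicity of nitrogen, which would otherwise add to the aryne, and stores the carbon of the later N-methyl group.

Step 6
Reactants: 10 methyl (1R,3R)-6,8-bis(benzyloxy)-1,3-dimethyl-3,4-dihydroisoquinoline-2(1H)-carboxylate
Product: 11 methyl (1R,3R)-5-acetyl-6,8-bis(benzyloxy)-1,3-dimethyl-3,4-dihydroisoquinoline-2(1H)-carboxylate
Conditions: AcOH, (CF3CO)2O, CH2Cl2, 0 °C to rt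
Reagents that add atoms: acetic acid, CC(=O)O
Why: Friedel-Crafts acylation with the mixed anhydride made in the flask should go to C5 (ortho to O6, para to O8) because C7 is shielded by two benzyloxy groups, and it needs no metal Lewis acid that could strip the benzyl ethers.

Step 7
Reactants: 11 methyl (1R,3R)-5-acetyl-6,8-bis(benzyloxy)-1,3-dimethyl-3,4-dihydroisoquinoline-2(1H)-carboxylate
Product: 12 methyl (1R,3R)-5-acetyl-8-(benzyloxy)-6-hydroxy-1,3-dimethyl-3,4-dihydroisoquinoline-2(1H)-carboxylate
Conditions: MgBr2·OEt2, toluene-Et2O, 80 °C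
Reagents that add atoms: none
Why: In this chelation-controlled ether cleavage, magnesium held between the ketone oxygen and O6 activates only the ortho benzyl ether towards bromide, whereas the O8 benzyl ether has no carbonyl neighbour and should stay.

Step 8
Reactants: 12 methyl (1R,3R)-5-acetyl-8-(benzyloxy)-6-hydroxy-1,3-dimethyl-3,4-dihydroisoquinoline-2(1H)-carboxylate
Product: 13 methyl (1R,3R)-5-acetyl-8-(benzyloxy)-6-methoxy-1,3-dimethyl-3,4-dihydroisoquinoline-2(1H)-carboxylate
Conditions: MeI, K2CO3, DMF, 40 °C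
Reagents that add atoms: iodomethane, CI
Why: Williamson etherification of the only free phenol fixes the 6-OMe/8-OBn pattern, and carbonate is too weak a base to alkylate the ketone.

Step 9
Reactants: 13 methyl (1R,3R)-5-acetyl-8-(benzyloxy)-6-methoxy-1,3-dimethyl-3,4-dihydroisoquinoline-2(1H)-carboxylate
Product: 14 methyl (1R,3R)-8-(benzyloxy)-5-[(2E)-3-(dimethylamino)prop-2-enoyl]-6-methoxy-1,3-dimethyl-3,4-dihydroisoquinoline-2(1H)-carboxylate
Conditions: Me2NCH(OMe)2, toluene, 110 °C
Reagents that add atoms: N,N-dimethylformamide dimethyl acetal, COC(OC)N(C)C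
Why: Condensation of a methyl ketone with an amide acetal to the (E)-enaminone takes place at the unhindered methyl group and is therefore little affected by the two ortho substituents of the aryl ketone.

Step 10
Reactants: 14 methyl (1R,3R)-8-(benzyloxy)-5-[(2E)-3-(dimethylamino)prop-2-enoyl]-6-methoxy-1,3-dimethyl-3,4-dihydroisoquinoline-2(1H)-carboxylate
Product: 16 methyl (1R,3R)-8-(benzyloxy)-6-methoxy-5-(5-methoxy-6-oxo-6H-pyran-2-yl)-1,3-dimethyl-3,4-dihydroisoquinoline-2(1H)-carboxylate, via aminodihydropyranone 15 (not isolated)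
Conditions: MeOCH2COCl (2.5 equiv), Et3N, CH2Cl2, 0 °C to reflux
Reagents that add atoms: methoxyacetyl chloride, COCC(=O)Cl
Why: In this formal [4+2] cycloaddition of a ketene with the 1-oxadiene of an enaminone, the enaminone oxygen adds to the ketene carbonyl carbon (O1-C2), the resulting ester enolate closes on the vinylogous iminium carbon (C3-C4), and E1cB loss of dimethylamine from 15 aromatises the ring to the 2-pyrone while excess acid chloride takes up the amine.

Step 11
Reactants: 17 3-methoxy-5-methylphenol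
Product: 18 3-methoxy-5-methylphenyl isopropylcarbamate
Conditions: i-PrNCO, Et3N (cat.), CH2Cl2, rt
Reagents that add atoms: isopropyl isocyanate, CC(C)N=C=O
Why: Base-catalysed addition of a phenol to an isocyanate installs a strong ortho-directing group that can later be removed under mild basic conditions.

Step 12
Reactants: 18 3-methoxy-5-methylphenyl isopropylcarbamate
Product: 22 3-methoxy-5-methyl-2-(trimethylsilyl)phenyl isopropylcarbamate, via N-silyl carbamate 19 (not isolated), via aryllithium 20 (not isolated), via N-silyl C-silyl carbamate 21 (not isolated)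
Conditions: TBSOTf, TMEDA, Et2O, 0 °C to rt; n-BuLi, TMEDA, -78 °C; Me3SiCl, -78 °C to rt; aq. NaHSO4
Reagents that add atoms: chlorotrimethylsilane, C[Si](C)(C)Cl
Why: In this directed ortho-metalation, transient N-silylation masks the carbamate N-H, the carbamate and methoxy groups together acidify the C2-H between them so that lithiation and silylation occur only there, and the N-silyl group falls off in the acidic work-up.

Step 13
Reactants: 22 3-methoxy-5-methyl-2-(trimethylsilyl)phenyl isopropylcarbamate
Product: 24 3-methoxy-5-methyl-2-(trimethylsilyl)phenyl trifluoromethanesulfonate, via 2-silylphenol 23 (not isolated)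
Conditions: DBU, Et2NH, MeCN, 40 °C; then PhNTf2, rt
Reagents that add atoms: N-phenylbis(trifluoromethanesulfonimide), O=S(=O)(N(c1ccccc1)S(=O)(=O)C(F)(F)F)C(F)(F)F
Why: Base-induced E1cB cleavage of the secondary carbamate, with Et2NH trapping the isocyanate as a urea, frees the hindered phenoxide, which PhNTf2 triflates in the same flask under conditions that spare the aryl-silicon bond.

Step 14
Reactants: 16 methyl (1R,3R)-8-(benzyloxy)-6-methoxy-5-(5-methoxy-6-oxo-6H-pyran-2-yl)-1,3-dimethyl-3,4-dihydroisoquinoline-2(1H)-carboxylate; 24 3-methoxy-5-methyl-2-(trimethylsilyl)phenyl trifluoromethanesulfonate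
Product: 27 methyl (1R,3R)-8-(benzyloxy)-5-(4,5-dimethoxy-7-methylnaphthalen-1-yl)-6-methoxy-1,3-dimethyl-3,4-dihydroisoquinoline-2(1H)-carboxylate, via 3-methoxy-5-methylbenzyne 25 (not isolated), via bridged lactone 26 (not isolated)
Conditions: 24 (2.5 equiv, slow addition), CsF, MeCN, 60 °C
Reagents that add atoms: none
Why: Fluoride attacks the silicon of 24 and triflate leaves, giving aryne 25, whose strained triple bond adds suprafacially across C6 and C3 of the electron-rich pyrone diene in an asynchronous concerted [4+2] cycloaddition, C8'-C8a' forming ahead of C5'-C4a'. The closest known reaction type is the Diels-Alder reaction of 2-pyrones with arynes released from silylaryl triflates, followed by retro-Diels-Alder loss of CO2, an established way to naphthalenes. Ring C is closed intermolecularly by this cycloaddition as the carbocyclic six-membered ring of the benzo-fused 2-oxabicyclo[2.2.2]octadienone 26 and becomes aromatic when the O-C(=O) bridge leaves as CO2, so no oxidation is needed. The two bridgehead stereocentres of 26 are erased again and no permanent stereocentre is formed, C1 and C3 are spectators, and the new biaryl axis is not controlled, so both atropo-diastereomers are expected. The step needs regioselectivity: the 3-methoxy group makes C6 the diene terminus with the larger HOMO coefficient, the inductive pull of the aryne methoxy group makes the remote aryne carbon (later C8a') the electrophilic one, and the bulky C6 aryl group also avoids the aryne methoxy group, so electronic and steric bias both place the two methoxy groups peri at C4' and C5'. Chemoselectivity rests on the carbamate (no nucleophilic nitrogen) and the benzyl ether (no free phenol), neither of which reacts with fluoride or with the aryne.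

Step 15
Reactants: 27 methyl (1R,3R)-8-(benzyloxy)-5-(4,5-dimethoxy-7-methylnaphthalen-1-yl)-6-methoxy-1,3-dimethyl-3,4-dihydroisoquinoline-2(1H)-carboxylate
Product: 28 (1R,3R)-8-(benzyloxy)-5-(4,5-dimethoxy-7-methylnaphthalen-1-yl)-6-methoxy-1,2,3-trimethyl-1,2,3,4-tetrahydroisoquinoline
Conditions: LiAlH4, THF, reflux
Reagents that add atoms: none
Why: Exhaustive hydride reduction of a carbamate to the N-methylamine, through formamide and iminium stages, is standard for tetrahydroisoquinolines and leaves the aryl ethers, the benzyl ether and both stereocentres untouched.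

Step 16
Reactants: 28 (1R,3R)-8-(benzyloxy)-5-(4,5-dimethoxy-7-methylnaphthalen-1-yl)-6-methoxy-1,2,3-trimethyl-1,2,3,4-tetrahydroisoquinoline
Product: 29 ancistrocongoline B, (1R,3R)-5-(4,5-dimethoxy-7-methylnaphthalen-1-yl)-6-methoxy-1,2,3-trimethyl-1,2,3,4-tetrahydroisoquinolin-8-ol
Conditions: H2 (1 atm), Pd/C, MeOH-EtOAc, rt
Reagents that add atoms: none
Why: Catalytic hydrogenolysis should cleave only the O-benzyl bond, because the endocyclic C1-N bond of the hindered tertiary amine is inert under these mild conditions, and this frees the C8 phenol.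

Compound list
1 | 1,3-bis(benzyloxy)-5-bromobenzene | Brc1cc(OCc2ccccc2)cc(OCc2ccccc2)c1 | starting material
2 | tert-butyl (4R)-4-methyl-1,2,3-oxathiazolidine-3-carboxylate 2,2-dioxide (cyclic sulfamidate of N-Boc-D-alaninol) | C[C@@H]1COS(=O)(=O)N1C(=O)OC(C)(C)C | starting material
3 | 3,5-bis(benzyloxy)phenylmagnesium bromide | Br[Mg]c1cc(OCc2ccccc2)cc(OCc2ccccc2)c1 | intermediate
4 | bromomagnesium (R)-N-Boc-N-[1-[3,5-bis(benzyloxy)phenyl]propan-2-yl]sulfamate | C[C@@H](N(C(=O)OC(C)(C)C)S(=O)(=O)[O-])Cc1cc(OCc2ccccc2)cc(OCc2ccccc2)c1.[Mg+]Br | intermediate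
5 | tert-butyl [(2R)-1-[3,5-bis(benzyloxy)phenyl]propan-2-yl]carbamate | C[C@@H](NC(=O)OC(C)(C)C)Cc1cc(OCc2ccccc2)cc(OCc2ccccc2)c1 | intermediate
6 | (2R)-1-[3,5-bis(benzyloxy)phenyl]propan-2-aminium chloride | C[C@@H]([NH3+])Cc1cc(OCc2ccccc2)cc(OCc2ccccc2)c1.[Cl-] | intermediate
7 | N-[(2R)-1-[3,5-bis(benzyloxy)phenyl]propan-2-yl]acetamide | C[C@@H](NC(C)=O)Cc1cc(OCc2ccccc2)cc(OCc2ccccc2)c1 | intermediate
8 | (3R)-6,8-bis(benzyloxy)-1,3-dimethyl-3,4-dihydroisoquinoline | c1ccccc1COc1cc(OCc3ccccc3)c2c(c1)C[C@@H](C)N=C2C | intermediate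
9 | (1R,3R)-6,8-bis(benzyloxy)-1,3-dimethyl-1,2,3,4-tetrahydroisoquinoline (trans) | c1ccccc1COc1cc(OCc3ccccc3)c2c(c1)C[C@@H](C)N[C@@H]2C | intermediate
10 | methyl (1R,3R)-6,8-bis(benzyloxy)-1,3-dimethyl-3,4-dihydroisoquinoline-2(1H)-carboxylate | c1ccccc1COc1cc(OCc3ccccc3)c2c(c1)C[C@@H](C)N(C(=O)OC)[C@@H]2C | intermediate
11 | methyl (1R,3R)-5-acetyl-6,8-bis(benzyloxy)-1,3-dimethyl-3,4-dihydroisoquinoline-2(1H)-carboxylate | CC(=O)c1c(OCc2ccccc2)cc(OCc2ccccc2)c2c1C[C@@H](C)N(C(=O)OC)[C@@H]2C | intermediate
12 | methyl (1R,3R)-5-acetyl-8-(benzyloxy)-6-hydroxy-1,3-dimethyl-3,4-dihydroisoquinoline-2(1H)-carboxylate | CC(=O)c1c(O)cc(OCc2ccccc2)c2c1C[C@@H](C)N(C(=O)OC)[C@@H]2C | intermediate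
13 | methyl (1R,3R)-5-acetyl-8-(benzyloxy)-6-methoxy-1,3-dimethyl-3,4-dihydroisoquinoline-2(1H)-carboxylate | CC(=O)c1c(OC)cc(OCc2ccccc2)c2c1C[C@@H](C)N(C(=O)OC)[C@@H]2C | intermediate
14 | methyl (1R,3R)-8-(benzyloxy)-5-[(2E)-3-(dimethylamino)prop-2-enoyl]-6-methoxy-1,3-dimethyl-3,4-dihydroisoquinoline-2(1H)-carboxylate | CN(C)/C=C/C(=O)c1c(OC)cc(OCc2ccccc2)c2c1C[C@@H](C)N(C(=O)OC)[C@@H]2C | intermediate
15 | 6-aryl-4-(dimethylamino)-3-methoxy-3,4-dihydro-2H-pyran-2-one (aryl = C5 of the isoquinoline of 14; C3 and C4 of the pyranone unassigned) | COC1C(N(C)C)C=C(OC1=O)c1c(OC)cc(OCc2ccccc2)c2c1C[C@@H](C)N(C(=O)OC)[C@@H]2C | intermediate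
16 | methyl (1R,3R)-8-(benzyloxy)-6-methoxy-5-(5-methoxy-6-oxo-6H-pyran-2-yl)-1,3-dimethyl-3,4-dihydroisoquinoline-2(1H)-carboxylate | COc1cc(OCc2ccccc2)c2c(c1-c1ccc(OC)c(=O)o1)C[C@@H](C)N(C(=O)OC)[C@@H]2C | intermediate
17 | 3-methoxy-5-methylphenol | COc1cc(C)cc(O)c1 | starting material
18 | 3-methoxy-5-methylphenyl isopropylcarbamate | COc1cc(C)cc(OC(=O)NC(C)C)c1 | intermediate
19 | 3-methoxy-5-methylphenyl N-(tert-butyldimethylsilyl)-N-isopropylcarbamate | COc1cc(C)cc(OC(=O)N(C(C)C)[Si](C)(C)C(C)(C)C)c1 | intermediate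
20 | 2-lithio derivative of 19 | COc1cc(C)cc(OC(=O)N(C(C)C)[Si](C)(C)C(C)(C)C)c1[Li] | intermediate
21 | 3-methoxy-5-methyl-2-(trimethylsilyl)phenyl N-(tert-butyldimethylsilyl)-N-isopropylcarbamate | COc1cc(C)cc(OC(=O)N(C(C)C)[Si](C)(C)C(C)(C)C)c1[Si](C)(C)C | intermediate
22 | 3-methoxy-5-methyl-2-(trimethylsilyl)phenyl isopropylcarbamate | COc1cc(C)cc(OC(=O)NC(C)C)c1[Si](C)(C)C | intermediate
23 | 3-methoxy-5-methyl-2-(trimethylsilyl)phenol | COc1cc(C)cc(O)c1[Si](C)(C)C | intermediate
24 | 3-methoxy-5-methyl-2-(trimethylsilyl)phenyl trifluoromethanesulfonate | COc1cc(C)cc(OS(=O)(=O)C(F)(F)F)c1[Si](C)(C)C | intermediate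
25 | 3-methoxy-5-methylbenzyne | COC1=CC(C)=CC#C1 | intermediate
26 | benzo-fused 2-oxabicyclo[2.2.2]octa-5,7-dien-3-one adduct of 16 and 25 (bridgeheads C-OMe and C-aryl, both bridgehead configurations) | COC12C=CC(c3c(OC)cc(OCc4ccccc4)c4c3C[C@@H](C)N(C(=O)OC)[C@@H]4C)(OC1=O)c1cc(C)cc(OC)c12 | intermediate
27 | methyl (1R,3R)-8-(benzyloxy)-5-(4,5-dimethoxy-7-methylnaphthalen-1-yl)-6-methoxy-1,3-dimethyl-3,4-dihydroisoquinoline-2(1H)-carboxylate | COc1cc(OCc2ccccc2)c2c(c1-c1ccc(OC)c3c(OC)cc(C)cc13)C[C@@H](C)N(C(=O)OC)[C@@H]2C | intermediate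
28 | (1R,3R)-8-(benzyloxy)-5-(4,5-dimethoxy-7-methylnaphthalen-1-yl)-6-methoxy-1,2,3-trimethyl-1,2,3,4-tetrahydroisoquinoline | COc1cc(OCc2ccccc2)c2c(c1-c1ccc(OC)c3c(OC)cc(C)cc13)C[C@@H](C)N(C)[C@@H]2C | intermediate
29 | ancistrocongoline B, (1R,3R)-5-(4,5-dimethoxy-7-methylnaphthalen-1-yl)-6-methoxy-1,2,3-trimethyl-1,2,3,4-tetrahydroisoquinolin-8-ol | COc1cc(O)c2c(c1-c1ccc(OC)c3c(OC)cc(C)cc13)C[C@@H](C)N(C)[C@@H]2C | target

Total step count: 16.
Longest linear sequence: 13 steps (steps 1 to 10 and 14 to 16). Steps 11 to 13 form the aryne branch.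

Steps most likely to fail

**Step 14.**
- What may go wrong: the short-lived aryne may be consumed by self-reaction before the crowded C6 terminus of the diene traps it, or the two orientations of addition may compete.
- The fallback sets out from 16 and replaces the aryne by a persistent ring D dienophile that tolerates long heating.
- Commercial 5-methylcyclohex-2-en-1-one is brominated (Br2, CH2Cl2, 0 °C) to 2,3-dibromo-5-methylcyclohexan-1-one F1. Et3N then eliminates HBr to give 2-bromo-5-methylcyclohex-2-en-1-one F2.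
- Heating 16 with this enone (toluene, 2,6-lutidine, sealed tube, 150 °C) should join pyrone C6 to the enone beta carbon in a normal-demand Diels-Alder reaction and give the bridged bromo lactone F3.
- That adduct loses CO2 and HBr on the spot to give the tetralone F4.
- Aerobic dehydrogenation (Pd(O2CCF3)2 cat., 2-(dimethylamino)pyridine, TsOH, O2, DMSO, 80 °C) gives the naphthol F5.
- O-methylation (MeI, K2CO3, DMF) comes back to the route at 27.

**Step 10.**
- What may go wrong: C-acylation of the enaminone at its alpha carbon, or [2+2] addition of the ketene to the enamine double bond, may outrun the ring-forming pathway.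
- The fallback sets out from 14 and builds the same two bonds stepwise by anionic chemistry.
- Methyl methoxyacetate is deprotonated (LDA, THF, -78 °C) to the lithium enolate of methyl methoxyacetate F6.
- This enolate adds to the beta carbon of 14 and expels dimethylamide (Benary-type addition-elimination; the flanked ketone resists 1,2-attack). The product is the keto ester F7.
- Equilibration through its dienol and lactonisation (DBU, toluene, 80 °C) come back to the route at 16.

**Step 6.**
- What may go wrong: the mild acylating agent may be too slow at the flanked C5 position, while stronger activation invites loss of benzyl groups or ionisation at C1 with erosion of the trans relationship.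
- The fallback sets out from 10 and separates ring substitution from carbon-carbon bond formation.
- Bromination (NBS, MeCN, 0 °C) should give the 5-bromide F8.
- Stille coupling with tributyl(1-ethoxyvinyl)stannane (Pd(PPh3)4, toluene, 100 °C) gives the enol ether F9.
- Hydrolysis (1 M HCl, THF, rt) comes back to the route at 11.

Further compounds
F1 | step 14 | 2,3-dibromo-5-methylcyclohexan-1-one | CC1CC(Br)C(Br)C(=O)C1
F2 | step 14 | 2-bromo-5-methylcyclohex-2-en-1-one | CC1CC=C(Br)C(=O)C1
F3 | step 14 | bridged bromo lactone, Diels-Alder adduct of 16 and F2 (new stereocentres unassigned) | COC12C=CC(c3c(OC)cc(OCc4ccccc4)c4c3C[C@@H](C)N(C(=O)OC)[C@@H]4C)(OC1=O)C1CC(C)CC(=O)C12Br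
F4 | step 14 | methyl (1R,3R)-8-(benzyloxy)-6-methoxy-5-(4-methoxy-7-methyl-5-oxo-5,6,7,8-tetrahydronaphthalen-1-yl)-1,3-dimethyl-3,4-dihydroisoquinoline-2(1H)-carboxylate (methyl-bearing ring D carbon unassigned) | COc1ccc(-c3c(OC)cc(OCc4ccccc4)c4c3C[C@@H](C)N(C(=O)OC)[C@@H]4C)c2c1C(=O)CC(C)C2
F5 | step 14 | methyl (1R,3R)-8-(benzyloxy)-5-(5-hydroxy-4-methoxy-7-methylnaphthalen-1-yl)-6-methoxy-1,3-dimethyl-3,4-dihydroisoquinoline-2(1H)-carboxylate | COc1ccc(-c3c(OC)cc(OCc4ccccc4)c4c3C[C@@H](C)N(C(=O)OC)[C@@H]4C)c2cc(C)cc(O)c12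
F6 | step 10 | lithium enolate of methyl methoxyacetate | COC=C([O-])OC.[Li+]
F7 | step 10 | methyl (1R,3R)-8-(benzyloxy)-5-[(2E)-4,5-dimethoxy-5-oxopent-2-enoyl]-6-methoxy-1,3-dimethyl-3,4-dihydroisoquinoline-2(1H)-carboxylate (methoxy-bearing side-chain carbon unassigned) | COC(=O)C(OC)/C=C/C(=O)c1c(OC)cc(OCc2ccccc2)c2c1C[C@@H](C)N(C(=O)OC)[C@@H]2C
F8 | step 6 | methyl (1R,3R)-6,8-bis(benzyloxy)-5-bromo-1,3-dimethyl-3,4-dihydroisoquinoline-2(1H)-carboxylate | Brc1c(OCc2ccccc2)cc(OCc2ccccc2)c2c1C[C@@H](C)N(C(=O)OC)[C@@H]2C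
F9 | step 6 | methyl (1R,3R)-6,8-bis(benzyloxy)-5-(1-ethoxyvinyl)-1,3-dimethyl-3,4-dihydroisoquinoline-2(1H)-carboxylate | C=C(OCC)c1c(OCc2ccccc2)cc(OCc2ccccc2)c2c1C[C@@H](C)N(C(=O)OC)[C@@H]2C
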